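The earlier runs and the new flask are calculated on assumed constants; the scatter is artificial.

Friday's flask holds starting material and free catalyst from the start and receives the coupling partner by a steady feed over 10 h, so the question is how much of the target-making time the partner misses.

| setting | ochre | blue | red | Friday's | Wednesday's | Sunday's |
|---|---|---|---|---|---|---|
| starting material | 44 mM | 44 mM | 44 mM | 44 mM | 44 mM | 44 mM |
| coupling partner | 57.2 mM | 57.2 mM | 57.2 mM | 57.2 mM (fed, over 10 h) | 57.2 mM | 57.2 mM |
| second substrate | 8.8 mM | 5.9 mM | 13 mM | 8.80 mM | 8.80 mM | 8.80 mM (fed, over 10 h) |
| free catalyst | 1.7 mM | 1.7 mM | 1.7 mM | 1.7 mM | 1.7 mM | 1.7 mM |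
| added ligand | 2.4 mM | 2.4 mM | 2.4 mM | 2.4 mM | 2.4 mM | 2.4 mM |
| remark | run made earlier | run made earlier | run made earlier | all else is in the flask from the start; the feed brings no volume worth counting | everything together at the start | all else is in the flask from the start; the feed brings no volume worth counting |
| time |  |  |  | 15 h | 15 h | 15 h |

| run | time / h | target / % |
|---|---|---|
| ochre | 0.667 | 6 |
| ochre | 1.33 | 9 |
| ochre | 2.50 | 15 |
| ochre | 5.00 | 22 |
| ochre | 10.0 | 29 |
| blue | 1.33 | 11 |
| blue | 2.50 | 17 |
| blue | 5.00 | 23 |
| blue | 10.0 | 27 |
| blue | 20.0 | 34 |
| red | 4.00 | 19 |
| red | 8.00 | 24 |
| red | 10.0 | 26 |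
| red | 15.0 | 30 |
| red | 20.0 | 28 |

(readings scatter by 1.5 percentage points)



* the best flask by amount of target, in percent of the starting material charged; "all alike" if 1.5 percentage points covers them all (Friday's / Wednesday's / Sunday's / all alike)
* amount of target at the end, in percent of the starting material charged, Friday's
* amount of target at the end, in percent of the starting material charged, Wednesday's
* amount of target at the end, in percent of the starting material charged, Sunday's

At 10.0 h the ochre, blue and red runs read 29%, 27% and 26%, with second substrate from 5.9 mM to 13 mM, so these readings show no effect of it beyond the scatter, and Wednesday's and Sunday's should both stand near the 30% that the red run reads at 15.0 h. The curve is front-loaded: the ochre run has half of that amount by 2.50 h, when Friday's feed has brought 25.0% of the partner.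

Two extreme versions of Friday's can be reckoned in the head. If the rate ignored the partner, the feed would cost nothing and Friday's would reach that same ceiling of 30%. If the rate were first order in the partner, each gain of the ochre run would shrink to the share of partner fed at the middle of its interval, the last gain up to the red reading counting whole, and the shrunken gains sum to 10.7%, the fed floor. That floor should err low, since its weights measure against a full charge, while the earlier runs spend partner on target, about 13.2 mM if one to one, a quarter of the charge. So this reckoning puts Friday's between floor and ceiling, below the other two flasks, which it leaves alike.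

The forecast, which unlike this reckoning ranks those two, named Wednesday's best, with 26% for Friday's (range 15% to 40%), 31% for Wednesday's and 29% for Sunday's, and remarked: “The partner was never varied, so Friday's is uncertain”.

The flasks give 17.3% for Friday's, 29.9% for Wednesday's and 32.2% for Sunday's, so Sunday's is best.

    free catalyst + target → free catalyst + over-reaction product (k = 0.00990 L mol⁻¹ s⁻¹)
    starting material + coupling partner + free catalyst → free catalyst + target (k = 0.390 L² mol⁻² s⁻¹)
    second substrate + coupling partner + free catalyst → free catalyst + second product (k = 5.30 L² mol⁻² s⁻¹)
    2 free catalyst → spent catalyst (k = 0.0300 L mol⁻¹ s⁻¹)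
    free catalyst + added ligand ⇌ idle complex (K = 1100 L mol⁻¹, k = 0.00700 L mol⁻¹ s⁻¹)

In Friday's the coupling of starting material ran while free catalyst sank to 16.6% of the catalyst charged by 10.0 h, with 65.5% as spent catalyst and 18.0% as idle complex, and half of that coupling's turnover up to 15 h was done by 7.66 h. Second substrate still stood at 15.3% of its charge at that same 10.0 h, beside 7.46 mM of second product, and Friday's ended at 1.61 times the fed floor. With 97 mM of partner in the same feed, the floor scales to 18.2%, and that factor makes it 29.3%; the neighbour computes to 28.5%.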